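The earlier runs and the new flask were generated by integration on assumed constants; scatter was added.

0.656 is the number you take over: call it S, the target share, meaning target gained per substrate used up (the selectivity), read here from the violet run at 12.0 min. As long as target, once made, stays target, S is also the rate at which target is made over the rate at which substrate goes, and time drops out of it; that is my assumption, and the violet run can test it up to 20.0 min and no further. The same run reads 0.628 at 1.33 min, a gap that the scatter of 1.5 percentage points per reading can cover, while its substrate fell from 57 % to 7 % and then read 7 % at 20.0 min.

the same everywhere: catalyst 20 mM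

| charge | substrate | reagent | temperature | remark | time |
|---|---|---|---|---|---|
| violet | 2 M | 2.8 M | −25 °C | run made earlier |  |
| midnight | 2.0 M | 1.90 M | −25 °C |  | 3.0 h |
| winter | 2.0 M | 1.90 M | 0 °C |  | 3.0 h |
| dusk | 2.0 M | 1.90 M | 25 °C |  | 3.0 h |
| summer | 2.0 M | 1.90 M |  | at −25 °C until 50 min, from then on at 25 °C | 3.0 h |

violet run (percent of the substrate charged)

| time / min | target / % | substrate / % |
|---|---|---|
| 1.33 | 27 | 57 |
| 2.00 | 34 | 45 |
| 3.00 | 43 | 35 |
| 5.00 | 51 | 22 |
| 8.00 | 57 | 15 |
| 12.0 | 61 | 7 |
| 20.0 | 60 | 7 |

(readings scatter by 1.5 percentage points)

- the earlier runs were read with a standard deviation of 1.5 percentage points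
- the earlier runs do not show what temperature does; that part of a forecast is a guess
- a reading or a percentage of target counts all its forms, free or not

* which flask leads in amount of target, in percent of the substrate charged ("all alike" within 1.5 percentage points) (midnight / winter / dusk / summer / all alike)
* how much target is there at the end, in percent of the substrate charged: midnight
* how much target is there at the end, in percent of the substrate charged: winter
* how much target is there at the end, in percent of the substrate charged: dusk
* how much target is there at the end, in percent of the substrate charged: summer

Here is what you will find. Each flask holds 2.0 M of substrate and 1.90 M of reagent. I assume one reagent takes one substrate, which makes reagent the limiting reagent: 95.0 % of the substrate can go, and with S my ceiling is 62.3 % target. When you come, take the substrate gone and multiply by S to get the target you should see, provided that assumption still holds after the 20.0 min the violet run covers. Midnight runs at the temperature of the violet run, and its 3.0 h is longer than that run lasted, so expect its substrate to have stopped. Leave the baths as they are, because S was read at −25 °C; for winter, dusk and summer after 50 min it is a guess.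

The forecast says all alike, with 41 % for midnight, 41 % for winter, 40 % for dusk and 41 % for summer, holding that the stop “looks like reagent exhaustion”, and its midnight figure stands below my ceiling.

Midnight ends at 34.8 % target and leads winter at 25.8 %, dusk at 23.5 % and summer at 23.5 %, with 46.5 % of its substrate standing as isomer of the product A.

    substrate + reagent ⇌ target (K = 7.70 /M, k = 1.30 /M/min, Ea = 54.0 kJ/mol, ΔH = 3.00 kJ/mol)
    substrate + reagent ⇌ isomer of the product A (K = 15.0 /M, k = 0.630 /M/min, Ea = 55.0 kJ/mol, ΔH = 8.00 kJ/mol)
    target + catalyst ⇌ isomer of the product A + catalyst, rate k3*[catalyst]*[target] forward; the back reaction follows from the equilibrium constant (k = 3.80 /M/min, Ea = 62.0 kJ/mol)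
    target ⇌ isomer of the product B (K = 0.400, k = 0.00330 /min, Ea = 96.0 kJ/mol, ΔH = −8.00 kJ/mol)
    crystals ⇌ target, rate k5*(cs5 - [target]) while solid is left; crystals form when [target] > cs5 (solubility = 0.710 M, k = 3.30 /min)
    (constants at 0 °C)

In midnight, 81.6 % of the substrate used, times S, gives 53.5 %, more than was found, and its share at the end is 0.426. Summer at 50 min shows a share of 0.577, with 47.4 % target. At 3.00 h its share is 0.275, with 55.1 % isomer of the product A.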